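**Assumption:** 2, 5 and 18 are bought as such. Positions are in labdane numbering (C2 carbinol, C4 gem-dimethyl carbon, C5/C10 ring fusion, C8 methylidene carbon, C9 side-chain carbon, C11–C16 side chain). The SMILES is read as the (2R,5R,9R,10R) ent-labdane with an equatorial 2-OH and a 13E alkene (CH2OAc trans to CO2H).

## Retrosynthetic overview

1. Target 23 ⇐ dihydroxy acid 21 ⇐ methyl ester 20: the acetate and the free acid are set last.
2. C12–C13: radical nickel cross-electrophile coupling of decalin iodide 17 with the Z-iodoenoate 19, which fixes the 13E geometry.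
3. Key disconnection C4–C5 and C9–C10: acyclic trienediol 15 → decalin 16 in one hydrogen-atom-transfer radical cascade. Ring A closes first, ring B second, and the C8 radical ends as the 8(17)-alkene. The C2 carbinol is the only stereocentre going in.
4. 15 ⇐ epoxide 4 by two rounds of acetylide addition and zirconium-catalysed carboalumination/oxirane opening (both E-alkenes).
5. 4 ⇐ (R)-epichlorohydrin 1 + isopropenylmagnesium bromide 2.

## Route

**Step 1**
Reactants: 1 (R)-epichlorohydrin; 2 isopropenylmagnesium bromide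
Product: 4 (2R)-2-(2-methylprop-2-en-1-yl)oxirane, via bromomagnesium chlorohydrin alkoxide 3 (not isolated)
Conditions: CuI (5 mol %), THF, −40 → −10 °C; then 5 M aq. NaOH, 23 °C
Reagents that add atoms: none
Why: Copper-catalysed Grignard opening of the epoxide at its CH2 end, then Williamson-type closure of the alkoxide onto the CH2Cl carbon; the C–O bond of the stereocentre is never broken, so (R) is kept.

**Step 2**
Reactants: 4 (2R)-2-(2-methylprop-2-en-1-yl)oxirane; 5 lithium acetylide–ethylenediamine complex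
Product: 6 (4R)-6-methylhept-6-en-1-yn-4-ol
Conditions: 5 (1.5 equiv), DMSO, 0 → 23 °C; H2O
Reagents that add atoms: none
Why: SN2 opening of the terminal epoxide by acetylide at the unsubstituted carbon, which leaves the carbinol stereocentre untouched.

**Step 3**
Reactants: 6 (4R)-6-methylhept-6-en-1-yn-4-ol; 7 oxirane
Product: 10 (3E,6R)-4,8-dimethylnona-3,8-diene-1,6-diol, via alkenyldimethylalane 8 (not isolated), via lithium butylalanate 9 (not isolated)
Conditions: Me3Al (3 equiv), Cp2ZrCl2 (25 mol %), CH2Cl2, 0 → 23 °C; volatiles off; n-BuLi (2.2 equiv), THF, −78 °C; 7 (5 equiv), −78 → 0 °C; 1 M HCl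
Reagents that add atoms: trimethylaluminium, C[Al](C)C
Why: Negishi zirconium-catalysed syn-carboalumination puts CH3 on the internal and Al on the terminal alkyne carbon (this sets the E trisubstituted alkene), and the derived alanate transfers the alkenyl group to oxirane with retention; the 1,1-disubstituted alkene does not react.

**Step 4**
Reactants: 10 (3E,6R)-4,8-dimethylnona-3,8-diene-1,6-diol
Product: 11 (4R,6E)-9-iodo-2,6-dimethylnona-1,6-dien-4-ol
Conditions: I2 (1.05 equiv), PPh3, imidazole, CH2Cl2, −20 → 0 °C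
Reagents that add atoms: iodine, II
Why: Appel-type (Garegg–Samuelsson) iodination is much faster at the primary than at the secondary hydroxyl.

**Step 5**
Reactants: 11 (4R,6E)-9-iodo-2,6-dimethylnona-1,6-dien-4-ol; 5 lithium acetylide–ethylenediamine complex
Product: 12 (4R,6E)-2,6-dimethylundeca-1,6-dien-10-yn-4-ol
Conditions: 5 (3 equiv), DMSO, 10 → 23 °C; H2O
Reagents that add atoms: none
Why: SN2 alkylation of acetylide by the primary iodide in DMSO; one further equivalent is used up by the free hydroxyl.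

**Step 6**
Reactants: 12 (4R,6E)-2,6-dimethylundeca-1,6-dien-10-yn-4-ol; 7 oxirane
Product: 15 (3E,7E,10R)-4,8,12-trimethyltrideca-3,7,12-triene-1,10-diol, via alkenyldimethylalane 13 (not isolated), via lithium butylalanate 14 (not isolated)
Conditions: Me3Al (3 equiv), Cp2ZrCl2 (25 mol %), CH2Cl2, 0 → 23 °C; volatiles off; n-BuLi (2.2 equiv), THF, −78 °C; 7 (5 equiv), −78 → 0 °C; 1 M HCl
Reagents that add atoms: trimethylaluminium, C[Al](C)C
Why: Same Negishi carboalumination/alanate–oxirane opening as in step 3; it sets the second E trisubstituted alkene and adds C11–C12 with its hydroxyl.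

**Step 7 (key step)**
Reactants: 15 (3E,7E,10R)-4,8,12-trimethyltrideca-3,7,12-triene-1,10-diol
Product: 16 (2R,4aR,8R,8aR)-8-(2-hydroxyethyl)-4,4,8a-trimethyl-7-methylidenedecahydronaphthalen-2-ol
Conditions: Fe(acac)3 (1.5 equiv), PhSiH3 (1.5 equiv, slow addition), Co(dmgH)2(py)Cl (5 mol %), degassed EtOH/HOCH2CH2OH 5:1 (0.01 M), 40 °C
Reagents that add atoms: none
Why: Proposed new method: the iron hydride from Fe(acac)3 and PhSiH3 gives a hydrogen atom (Mukaiyama-type metal-hydride hydrogen-atom transfer) only to the unhindered 1,1-disubstituted alkene, and the tertiary C4 radical closes ring A 6-endo onto C5; the tertiary C10 radical then closes ring B 6-endo onto C9 through a chair–chair transition state with the C2 hydroxyl equatorial (an axial OH would clash with the axial C4 and C10 methyls), so the one stereocentre of 15 sets C5, C10 and C9 (trans ring fusion, C9 chain equatorial from the E alkene); the tertiary C8 radical is dehydrogenated by divalent cobaloxime at its least hindered β-hydrogen (the methyl, as in cobaloxime catalytic chain transfer) to give the exocyclic alkene, the cobalt hydride leaves as H2, and radicals stopped too early in the same way return mainly to 1,1-disubstituted alkenes that re-enter; closest known reaction types are the Fe(acac)3/PhSiH3 radical polyene cyclisation, the Cp2TiCl-mediated epoxypolyene bicyclisation that ends in an exocyclic alkene, and cobalt-catalysed hydrogen-atom-transfer cycloisomerisation of dienes.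

**Step 8**
Reactants: 16 (2R,4aR,8R,8aR)-8-(2-hydroxyethyl)-4,4,8a-trimethyl-7-methylidenedecahydronaphthalen-2-ol
Product: 17 (2R,4aR,8R,8aR)-8-(2-iodoethyl)-4,4,8a-trimethyl-7-methylidenedecahydronaphthalen-2-ol
Conditions: I2 (1.05 equiv), PPh3, imidazole, CH2Cl2, 0 °C
Reagents that add atoms: iodine, II
Why: Appel-type iodination picks the primary hydroxyl over the ring secondary one and does not touch the alkene.

**Step 9**
Reactants: 18 methyl 4-hydroxybut-2-ynoate
Product: 19 methyl (2Z)-4-hydroxy-3-iodobut-2-enoate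
Conditions: NaI (2 equiv), AcOH, 70 °C
Reagents that add atoms: sodium iodide, [Na+].[I-]
Why: Anti-hydroiodination of the ynoate (conjugate addition of iodide, protonation from the opposite side) gives the Z β-iodoenoate with I cis and CH2OH trans to the ester, so no lactone can form.

**Step 10**
Reactants: 17 (2R,4aR,8R,8aR)-8-(2-iodoethyl)-4,4,8a-trimethyl-7-methylidenedecahydronaphthalen-2-ol; 19 methyl (2Z)-4-hydroxy-3-iodobut-2-enoate
Product: 20 methyl (2E)-5-[(1R,4aR,7R,8aR)-7-hydroxy-5,5,8a-trimethyl-2-methylidenedecahydronaphthalen-1-yl]-3-(hydroxymethyl)pent-2-enoate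
Conditions: NiBr2(dme) (10 mol %), 4,4′-di-tert-butyl-2,2′-bipyridine (10 mol %), Zn dust (2 equiv), NaI (25 mol %), DMA, 23 °C; 19 (1.3 equiv)
Reagents that add atoms: none
Why: Nickel-catalysed reductive cross-electrophile coupling in which the primary C12 radical (iodine abstraction from 17 by monovalent nickel) is caught by the alkenylnickel from 19 and reductive elimination keeps the alkene geometry, so the chain ends cis to the ester (E descriptor); free hydroxyls are tolerated.

**Step 11**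
Reactants: 20 methyl (2E)-5-[(1R,4aR,7R,8aR)-7-hydroxy-5,5,8a-trimethyl-2-methylidenedecahydronaphthalen-1-yl]-3-(hydroxymethyl)pent-2-enoate
Product: 21 (2E)-5-[(1R,4aR,7R,8aR)-7-hydroxy-5,5,8a-trimethyl-2-methylidenedecahydronaphthalen-1-yl]-3-(hydroxymethyl)pent-2-enoic acid
Conditions: LiOH (3 equiv), THF/H2O 3:1, 0 → 23 °C; 1 M HCl to pH 3
Reagents that add atoms: lithium hydroxide, [Li+].[OH-]
Why: Plain saponification; the CH2OH is trans to the carboxyl and cannot lactonise, and no stereocentre is next to a carbonyl.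

**Step 12**
Reactants: 21 (2E)-5-[(1R,4aR,7R,8aR)-7-hydroxy-5,5,8a-trimethyl-2-methylidenedecahydronaphthalen-1-yl]-3-(hydroxymethyl)pent-2-enoic acid
Product: 23 (2E)-3-[(acetyloxy)methyl]-5-[(1R,4aR,7R,8aR)-7-hydroxy-5,5,8a-trimethyl-2-methylidenedecahydronaphthalen-1-yl]pent-2-enoic acid, via mixed acetic anhydride 22 (not isolated)
Conditions: AcCl (2.1 equiv), 2,4,6-collidine (4 equiv), CH2Cl2, −78 °C; then H2O, THF, 0 °C
Reagents that add atoms: acetyl chloride, CC(Cl)=O
Why: Acetyl chloride/collidine at −78 °C acetylates the primary allylic hydroxyl far faster than the ring secondary one; the carboxyl is acetylated too, as the mixed anhydride, which water cleaves again.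

## Compound list

1 | (R)-epichlorohydrin, (2R)-2-(chloromethyl)oxirane | ClC[C@H]1CO1 | starting material
2 | isopropenylmagnesium bromide (prop-1-en-2-ylmagnesium bromide) | C=C(C)[Mg]Br | starting material
3 | bromomagnesium (2R)-1-chloro-4-methylpent-4-en-2-olate | C=C(C)C[C@@H](O[Mg]Br)CCl | intermediate
4 | (2R)-2-(2-methylprop-2-en-1-yl)oxirane | C=C(C)C[C@@H]1CO1 | intermediate
5 | lithium acetylide–ethylenediamine complex | [Li+].[C-]#C.NCCN | starting material
6 | (4R)-6-methylhept-6-en-1-yn-4-ol | C=C(C)C[C@@H](O)CC#C | intermediate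
7 | oxirane (ethylene oxide) | C1CO1 | starting material
8 | [(1E,4R)-4-[(dimethylalumanyl)oxy]-2,6-dimethylhepta-1,6-dien-1-yl](dimethyl)alumane | C=C(C)C[C@@H](O[Al](C)C)C/C(C)=C/[Al](C)C | intermediate
9 | lithium butyl[(1E,4R)-4-[(dimethylalumanyl)oxy]-2,6-dimethylhepta-1,6-dien-1-yl]dimethylaluminate | [Li+].C=C(C)C[C@@H](O[Al](C)C)C/C(C)=C/[Al-](C)(C)CCCC | intermediate
10 | (3E,6R)-4,8-dimethylnona-3,8-diene-1,6-diol | C=C(C)C[C@@H](O)C/C(C)=C/CCO | intermediate
11 | (4R,6E)-9-iodo-2,6-dimethylnona-1,6-dien-4-ol | C=C(C)C[C@@H](O)C/C(C)=C/CCI | intermediate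
12 | (4R,6E)-2,6-dimethylundeca-1,6-dien-10-yn-4-ol | C=C(C)C[C@@H](O)C/C(C)=C/CCC#C | intermediate
13 | [(1E,5E,8R)-8-[(dimethylalumanyl)oxy]-2,6,10-trimethylundeca-1,5,10-trien-1-yl](dimethyl)alumane | C=C(C)C[C@@H](O[Al](C)C)C/C(C)=C/CC/C(C)=C/[Al](C)C | intermediate
14 | lithium butyl[(1E,5E,8R)-8-[(dimethylalumanyl)oxy]-2,6,10-trimethylundeca-1,5,10-trien-1-yl]dimethylaluminate | [Li+].C=C(C)C[C@@H](O[Al](C)C)C/C(C)=C/CC/C(C)=C/[Al-](C)(C)CCCC | intermediate
15 | (3E,7E,10R)-4,8,12-trimethyltrideca-3,7,12-triene-1,10-diol | C=C(C)C[C@@H](O)C/C(C)=C/CC/C(C)=C/CCO | intermediate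
16 | (2R,4aR,8R,8aR)-8-(2-hydroxyethyl)-4,4,8a-trimethyl-7-methylidenedecahydronaphthalen-2-ol | C=C1CC[C@@H]2C(C)(C)C[C@@H](O)C[C@@]2(C)[C@@H]1CCO | intermediate
17 | (2R,4aR,8R,8aR)-8-(2-iodoethyl)-4,4,8a-trimethyl-7-methylidenedecahydronaphthalen-2-ol | C=C1CC[C@@H]2C(C)(C)C[C@@H](O)C[C@@]2(C)[C@@H]1CCI | intermediate
18 | methyl 4-hydroxybut-2-ynoate | COC(=O)C#CCO | starting material
19 | methyl (2Z)-4-hydroxy-3-iodobut-2-enoate | OC/C(I)=C/C(=O)OC | intermediate
20 | methyl (2E)-5-[(1R,4aR,7R,8aR)-7-hydroxy-5,5,8a-trimethyl-2-methylidenedecahydronaphthalen-1-yl]-3-(hydroxymethyl)pent-2-enoate | C=C1CC[C@@H]2C(C)(C)C[C@@H](O)C[C@@]2(C)[C@@H]1CC/C(=C\C(=O)OC)CO | intermediate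
21 | (2E)-5-[(1R,4aR,7R,8aR)-7-hydroxy-5,5,8a-trimethyl-2-methylidenedecahydronaphthalen-1-yl]-3-(hydroxymethyl)pent-2-enoic acid | C=C1CC[C@@H]2C(C)(C)C[C@@H](O)C[C@@]2(C)[C@@H]1CC/C(=C\C(=O)O)CO | intermediate
22 | acetic (2E)-3-[(acetyloxy)methyl]-5-[(1R,4aR,7R,8aR)-7-hydroxy-5,5,8a-trimethyl-2-methylidenedecahydronaphthalen-1-yl]pent-2-enoic anhydride | C=C1CC[C@@H]2C(C)(C)C[C@@H](O)C[C@@]2(C)[C@@H]1CC/C(=C\C(=O)OC(C)=O)COC(C)=O | intermediate
23 | (2E)-3-[(acetyloxy)methyl]-5-[(1R,4aR,7R,8aR)-7-hydroxy-5,5,8a-trimethyl-2-methylidenedecahydronaphthalen-1-yl]pent-2-enoic acid | C=C1CC[C@@H]2C(C)(C)C[C@@H](O)C[C@@]2(C)[C@@H]1CC/C(=C\C(=O)O)COC(C)=O | target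

## Step count and risks

Total steps: 12. Longest linear sequence: 11 (steps 1–8, then 10–12; step 9 is the side branch).

**Step 7 (most likely to fail).** The cascade may stop after ring A, the C8 radical may be reduced or lose the wrong hydrogen, and the iron hydride may re-open the product alkene. The fallback keeps the radical cascade but ends it by oxygen capture and a separate, stereoelectronically controlled elimination; it sets out from 15 and comes back at 16. Both hydroxyls of 15 are acetylated (Ac2O, pyridine, DMAP) to (3E,7E,10R)-4,8,12-trimethyltrideca-3,7,12-triene-1,10-diyl diacetate F1. F1 is cyclised under oxidative cobalt hydrogen-atom-transfer conditions (Co(salen) 5 mol %, N-fluoro-2,4,6-trimethylpyridinium tetrafluoroborate, (Me2SiH)2O, acetone/H2O, 0 °C). There the C8 radical is oxidised and taken up by water from the equatorial side, giving 2-[(1S,2S,4aR,7R,8aR)-7-acetoxy-2-hydroxy-2,5,5,8a-tetramethyldecahydronaphthalen-1-yl]ethyl acetate F2. The equatorial tertiary hydroxyl has no anti-periplanar ring hydrogen, so SOCl2/pyridine (CH2Cl2, −78 °C) eliminates into the methyl group and gives 2-[(1R,4aR,7R,8aR)-7-acetoxy-5,5,8a-trimethyl-2-methylidenedecahydronaphthalen-1-yl]ethyl acetate F3. K2CO3 in MeOH then removes both acetates and returns 16.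

**Step 10.** The β-iodoenoate may isomerise or dimerise on nickel, and the alkyl iodide may be reduced. The fallback replaces the radical coupling by a two-electron palladium/zinc coupling; it sets out from 17 and comes back at 20. 17 is silylated (Me3SiCl, imidazole, CH2Cl2) to {[(2R,4aR,8R,8aR)-8-(2-iodoethyl)-4,4,8a-trimethyl-7-methylidenedecahydronaphthalen-2-yl]oxy}(trimethyl)silane F4. Zinc insertion (Zn dust, LiCl, THF, 40 °C) gives iodo{2-[(1R,4aR,7R,8aR)-5,5,8a-trimethyl-2-methylidene-7-[(trimethylsilyl)oxy]decahydronaphthalen-1-yl]ethyl}zinc F5, which is used as formed. Negishi coupling (Pd(PPh3)4 5 mol %, THF, 23 °C) with methyl (2Z)-3-iodo-4-[(trimethylsilyl)oxy]but-2-enoate F6 (made from 19 with Me3SiCl and imidazole) gives methyl (2E)-5-[(1R,4aR,7R,8aR)-5,5,8a-trimethyl-2-methylidene-7-[(trimethylsilyl)oxy]decahydronaphthalen-1-yl]-3-{[(trimethylsilyl)oxy]methyl}pent-2-enoate F7. Citric acid in MeOH removes both silyl groups and gives 20.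

**Step 12.** The ring hydroxyl may be acetylated as well, or the mixed anhydride may acylate a second molecule. The fallback removes the selectivity problem with a protecting group; it sets out from 17 and comes back at the target 23. 17 is silylated (t-BuMe2SiOTf, 2,6-lutidine, CH2Cl2, −78 °C) to tert-butyl{[(2R,4aR,8R,8aR)-8-(2-iodoethyl)-4,4,8a-trimethyl-7-methylidenedecahydronaphthalen-2-yl]oxy}dimethylsilane F8. The nickel coupling of step 10 with 19 gives methyl (2E)-5-[(1R,4aR,7R,8aR)-7-{[tert-butyl(dimethyl)silyl]oxy}-5,5,8a-trimethyl-2-methylidenedecahydronaphthalen-1-yl]-3-(hydroxymethyl)pent-2-enoate F9. LiOH (THF/H2O) gives (2E)-5-[(1R,4aR,7R,8aR)-7-{[tert-butyl(dimethyl)silyl]oxy}-5,5,8a-trimethyl-2-methylidenedecahydronaphthalen-1-yl]-3-(hydroxymethyl)pent-2-enoic acid F10. Its only free hydroxyl is acetylated (Ac2O, pyridine, then water) to (2E)-3-[(acetyloxy)methyl]-5-[(1R,4aR,7R,8aR)-7-{[tert-butyl(dimethyl)silyl]oxy}-5,5,8a-trimethyl-2-methylidenedecahydronaphthalen-1-yl]pent-2-enoic acid F11. HF·pyridine (THF, 0 °C) removes the silyl ether and gives 23.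

## Further compounds

F1 | step 7 | (3E,7E,10R)-4,8,12-trimethyltrideca-3,7,12-triene-1,10-diyl diacetate | C=C(C)C[C@@H](OC(C)=O)C/C(C)=C/CC/C(C)=C/CCOC(C)=O
F2 | step 7 | 2-[(1S,2S,4aR,7R,8aR)-7-acetoxy-2-hydroxy-2,5,5,8a-tetramethyldecahydronaphthalen-1-yl]ethyl acetate | C[C@]1(O)CC[C@@H]2C(C)(C)C[C@@H](OC(C)=O)C[C@@]2(C)[C@@H]1CCOC(C)=O
F3 | step 7 | 2-[(1R,4aR,7R,8aR)-7-acetoxy-5,5,8a-trimethyl-2-methylidenedecahydronaphthalen-1-yl]ethyl acetate | C=C1CC[C@@H]2C(C)(C)C[C@@H](OC(C)=O)C[C@@]2(C)[C@@H]1CCOC(C)=O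
F4 | step 10 | {[(2R,4aR,8R,8aR)-8-(2-iodoethyl)-4,4,8a-trimethyl-7-methylidenedecahydronaphthalen-2-yl]oxy}(trimethyl)silane | C=C1CC[C@@H]2C(C)(C)C[C@@H](O[Si](C)(C)C)C[C@@]2(C)[C@@H]1CCI
F5 | step 10 | iodo{2-[(1R,4aR,7R,8aR)-5,5,8a-trimethyl-2-methylidene-7-[(trimethylsilyl)oxy]decahydronaphthalen-1-yl]ethyl}zinc | C=C1CC[C@@H]2C(C)(C)C[C@@H](O[Si](C)(C)C)C[C@@]2(C)[C@@H]1CC[Zn]I
F6 | step 10 | methyl (2Z)-3-iodo-4-[(trimethylsilyl)oxy]but-2-enoate | C[Si](C)(C)OC/C(I)=C/C(=O)OC
F7 | step 10 | methyl (2E)-5-[(1R,4aR,7R,8aR)-5,5,8a-trimethyl-2-methylidene-7-[(trimethylsilyl)oxy]decahydronaphthalen-1-yl]-3-{[(trimethylsilyl)oxy]methyl}pent-2-enoate | C=C1CC[C@@H]2C(C)(C)C[C@@H](O[Si](C)(C)C)C[C@@]2(C)[C@@H]1CC/C(=C\C(=O)OC)CO[Si](C)(C)C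
F8 | step 12 | tert-butyl{[(2R,4aR,8R,8aR)-8-(2-iodoethyl)-4,4,8a-trimethyl-7-methylidenedecahydronaphthalen-2-yl]oxy}dimethylsilane | C=C1CC[C@@H]2C(C)(C)C[C@@H](O[Si](C)(C)C(C)(C)C)C[C@@]2(C)[C@@H]1CCI
F9 | step 12 | methyl (2E)-5-[(1R,4aR,7R,8aR)-7-{[tert-butyl(dimethyl)silyl]oxy}-5,5,8a-trimethyl-2-methylidenedecahydronaphthalen-1-yl]-3-(hydroxymethyl)pent-2-enoate | C=C1CC[C@@H]2C(C)(C)C[C@@H](O[Si](C)(C)C(C)(C)C)C[C@@]2(C)[C@@H]1CC/C(=C\C(=O)OC)CO
F10 | step 12 | (2E)-5-[(1R,4aR,7R,8aR)-7-{[tert-butyl(dimethyl)silyl]oxy}-5,5,8a-trimethyl-2-methylidenedecahydronaphthalen-1-yl]-3-(hydroxymethyl)pent-2-enoic acid | C=C1CC[C@@H]2C(C)(C)C[C@@H](O[Si](C)(C)C(C)(C)C)C[C@@]2(C)[C@@H]1CC/C(=C\C(=O)O)CO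
F11 | step 12 | (2E)-3-[(acetyloxy)methyl]-5-[(1R,4aR,7R,8aR)-7-{[tert-butyl(dimethyl)silyl]oxy}-5,5,8a-trimethyl-2-methylidenedecahydronaphthalen-1-yl]pent-2-enoic acid | C=C1CC[C@@H]2C(C)(C)C[C@@H](O[Si](C)(C)C(C)(C)C)C[C@@]2(C)[C@@H]1CC/C(=C\C(=O)O)COC(C)=O
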